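**Plan**

- Cuts: lactone C3–CH2 (benzyl of ring C) by enolate alkylation; ring B aryl–CH2 bond at lactone C4 by aryl-copper opening of a cyclopropane-fused lactone made from (S)-epichlorohydrin and dimethyl malonate; in the arm on ring B the C2–C3H2 and C1–O bonds (Prins) and then the C1=C2 alkene (olefination); in the arm on ring C the C1–C2 bond (aldol).
- Enabling feature: the arm on ring B, O–C1H(ring A)–C2H(ring B)–C3H2–O, bridged through its two oxygens by one CH2, is a trans-4,5-diaryl-1,3-dioxane with both aryl groups equatorial. That is the Prins adduct of the E-stilbene ring A–CH=CH–ring B with two formaldehyde units, C3 being a formaldehyde carbon.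
- The two arms are diastereomers: (1S,2S) on ring B, (1S,2R) on ring C. Only the first fits the trans-dioxane; the second is made by a syn-aldol and carried as an acetonide.
- Forward order: E-stilbene, dioxane ring (Prins), lactone ring (cyclopropane lactone opened by the ring B Grignard reagent), decarboxylation, trans benzylation with the ring C/D bromide, opening of both acetals, hydrogenolysis.
- Stereochemistry: lactone C4 from (S)-epichlorohydrin; C3 by alkylation anti to the C4 substituent; the (1S,2S) arm from the chiral acid, the E alkene and chair closure; the (1S,2R) arm from (S)-4-benzyl-2-oxazolidinone.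

Key step: step 6

Remark: rings A/B are the outer/inner rings of the arm on the C4 benzyl group and rings C/D the inner/outer rings of the arm on the C3 benzyl group; the antipode of the acid catalyst in step 6 is taken to be the one that gives the (4S,5S) dioxane, to be assigned in a first screen.

**Route**

Step 1
Reactants: 1 4-(benzyloxy)-3-methoxybenzaldehyde
Product: 2 [4-(benzyloxy)-3-methoxyphenyl]methanol
Conditions: NaBH4, MeOH, 0 °C
Reagents that add atoms: none
Why: Borohydride reduction of an aromatic aldehyde; no stereocentre is formed.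

Step 2
Reactants: 2 [4-(benzyloxy)-3-methoxyphenyl]methanol
Product: 3 4-(benzyloxy)-3-methoxybenzyl bromide
Conditions: PBr3, CH2Cl2, 0 °C
Reagents that add atoms: phosphorus tribromide, BrP(Br)Br
Why: Bromination of an electron-rich benzylic alcohol through its phosphite ester (SN2 by bromide).

Step 3
Reactants: 3 4-(benzyloxy)-3-methoxybenzyl bromide
Product: 4 diethyl [4-(benzyloxy)-3-methoxybenzyl]phosphonate
Conditions: P(OEt)3 (neat), 130 °C
Reagents that add atoms: triethyl phosphite, CCOP(OCC)OCC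
Why: Michaelis–Arbuzov reaction of a primary benzylic bromide.

Step 4
Reactants: 4 diethyl [4-(benzyloxy)-3-methoxybenzyl]phosphonate; 5 5-bromo-2-hydroxy-3-methoxybenzaldehyde
Product: 6 2-[(E)-2-(4-benzyloxy-3-methoxyphenyl)ethenyl]-4-bromo-6-methoxyphenol
Conditions: KOtBu (2.5 equiv), DMF, 0 to 25 °C; 1 M HCl work-up
Reagents that add atoms: none
Why: Horner–Wadsworth–Emmons olefination, in which the benzylic phosphonate anion should give the E-stilbene through reversible addition and syn elimination of phosphate while the extra base carries the phenol through as its phenoxide.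

Step 5
Reactants: 6 2-[(E)-2-(4-benzyloxy-3-methoxyphenyl)ethenyl]-4-bromo-6-methoxyphenol
Product: 7 2-[(E)-2-(4-benzyloxy-3-methoxyphenyl)ethenyl]-4-bromo-6-methoxyphenyl pivalate
Conditions: PivCl, Et3N, DMAP (cat.), CH2Cl2, 0 to 25 °C
Reagents that add atoms: pivaloyl chloride, CC(C)(C)C(=O)Cl
Why: DMAP-catalysed O-acylation of the phenol, done after the olefination so that no acyl transfer to the olefination alkoxide can occur; the pivalate makes ring B electron-poor for step 6.

Step 6
Reactants: 7 2-[(E)-2-(4-benzyloxy-3-methoxyphenyl)ethenyl]-4-bromo-6-methoxyphenyl pivalate; 8 formaldehyde (two equivalents incorporated, supplied as paraformaldehyde)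
Product: 9 2-[(4S,5S)-4-(4-benzyloxy-3-methoxyphenyl)-1,3-dioxan-5-yl]-4-bromo-6-methoxyphenyl pivalate (trans)
Conditions: (CH2O)n (6 equiv), confined chiral imino-imidodiphosphoric acid (iIDP, BINOL-derived, N-triflyl; 10 mol %; the more acidic IDPi congener if turnover is low), CHCl3–cyclohexane, 25 °C
Reagents that add atoms: none
Why: Proposed new method: the confined chiral acid protonates formaldehyde inside its pocket and this oxocarbenium electrophile bonds to the alkene carbon beside ring B, whose own cation would be destabilised by the pivaloyloxy and bromo groups, so that positive charge builds on the carbon carrying the para-benzyloxy ring A. The closest known reactions are the confined-acid-catalysed enantioselective Prins reaction of styrenes with paraformaldehyde to 4-aryl-1,3-dioxanes and the racemic Prins reaction of 1-arylpropenes to trans-4,5-disubstituted dioxanes; a 1,2-diarylethene has not been shown in either. The one new ring, the 1,3-dioxane, closes by six-membered C–O bond formation of the hemiformal oxygen (from the second formaldehyde) onto the benzylic carbon C4, either as capture of the ion-paired cation or as the late stage of a concerted asynchronous addition. C5 is set when the catalyst pocket selects the alkene face for C–C bond formation; C4 follows from suprafacial addition to the E alkene or, if a free cation intervenes, from closure to the chair with both aryl groups equatorial, so both paths should give the trans ring. The step needs regioselectivity (CH2 on the ring B side), trans selectivity and face selectivity: the first rests on the electronic contrast between the two aryl rings, the second on the E geometry from step 4 and chair closure, the third on the catalyst alone.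

Step 7
Reactants: 9 2-[(4S,5S)-4-(4-benzyloxy-3-methoxyphenyl)-1,3-dioxan-5-yl]-4-bromo-6-methoxyphenyl pivalate
Product: 11 (4S,5S)-4-(4-benzyloxy-3-methoxyphenyl)-5-(2-benzyloxy-5-bromo-3-methoxyphenyl)-1,3-dioxane, via phenol 10 (not isolated)
Conditions: K2CO3, MeOH–THF, 60 °C; evaporate; BnBr, DMF, 25 °C
Reagents that add atoms: benzyl bromide, BrCc1ccccc1
Why: Methanolysis of the aryl ester (transesterification) followed by Williamson etherification of the phenoxide in the same flask, because the pivalate would not survive the organomagnesium step; the dioxane stereocentres are not touched.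

Step 8
Reactants: 12 dimethyl malonate; 13 (S)-epichlorohydrin
Product: 14 methyl (1R,5S)-2-oxo-3-oxabicyclo[3.1.0]hexane-1-carboxylate
Conditions: NaOMe, MeOH, 0 °C to reflux
Reagents that add atoms: none
Why: Malonate alkylation–cyclopropanation–lactonisation cascade: the malonate opens the epoxide at its CH2, the alkoxide closes a new epoxide by displacing chloride, and the malonate carbanion opens that epoxide 3-exo with inversion at the former C2, which fixes C5 as S and, through the obligatory cis fusion, C1 as R.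

Step 9
Reactants: 11 (4S,5S)-4-(4-benzyloxy-3-methoxyphenyl)-5-(2-benzyloxy-5-bromo-3-methoxyphenyl)-1,3-dioxane; 14 methyl (1R,5S)-2-oxo-3-oxabicyclo[3.1.0]hexane-1-carboxylate
Product: 16 methyl (3R,4S)-4-{4-benzyloxy-3-[(4S,5S)-4-(4-benzyloxy-3-methoxyphenyl)-1,3-dioxan-5-yl]-5-methoxybenzyl}-2-oxotetrahydrofuran-3-carboxylate, via arylmagnesium bromide 15 (not isolated)
Conditions: Mg turnings, LiCl, THF, 25 °C; then CuBr·SMe2 (15 mol %), 14 (1.3 equiv), THF, −30 to 0 °C; 1 M HCl
Reagents that add atoms: none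
Why: Copper-catalysed homoconjugate addition of an aryl Grignard reagent to the doubly activated cyclopropane at its CH2 carbon; C5 of 14 is untouched and becomes C4 (S) of the lactone, while the epimerisable C3 should settle trans on protonation.

Step 10
Reactants: 16 methyl (3R,4S)-4-{4-benzyloxy-3-[(4S,5S)-4-(4-benzyloxy-3-methoxyphenyl)-1,3-dioxan-5-yl]-5-methoxybenzyl}-2-oxotetrahydrofuran-3-carboxylate
Product: 17 (4S)-4-{4-benzyloxy-3-[(4S,5S)-4-(4-benzyloxy-3-methoxyphenyl)-1,3-dioxan-5-yl]-5-methoxybenzyl}dihydrofuran-2(3H)-one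
Conditions: LiCl, DMSO–H2O, 140 °C
Reagents that add atoms: none
Why: Krapcho dealkoxycarbonylation (chloride attack at the ester methyl, loss of CO2, protonation); C4 is not involved and the acetal and ethers are inert to neutral salt at this temperature.

Step 11
Reactants: 18 methyl 4-hydroxy-3-methoxybenzoate (methyl vanillate)
Product: 19 methyl 4-(allyloxy)-3-methoxybenzoate
Conditions: allyl bromide, K2CO3, acetone, reflux
Reagents that add atoms: allyl bromide, C=CCBr
Why: Williamson etherification of the phenol.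

Step 12
Reactants: 19 methyl 4-(allyloxy)-3-methoxybenzoate
Product: 20 methyl 3-allyl-4-hydroxy-5-methoxybenzoate
Conditions: N,N-diethylaniline, 200 °C
Reagents that add atoms: none
Why: Aromatic Claisen rearrangement to the only free ortho position, followed by tautomerisation to the phenol.

Step 13
Reactants: 20 methyl 3-allyl-4-hydroxy-5-methoxybenzoate
Product: 21 methyl 3-allyl-4-(benzyloxy)-5-methoxybenzoate
Conditions: BnBr, K2CO3, DMF, 25 °C
Reagents that add atoms: benzyl bromide, BrCc1ccccc1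
Why: Williamson etherification of the hindered phenol in a dipolar aprotic solvent.

Step 14
Reactants: 21 methyl 3-allyl-4-(benzyloxy)-5-methoxybenzoate
Product: 23 2-[2-(benzyloxy)-3-methoxy-5-(methoxycarbonyl)phenyl]acetic acid, via arylacetaldehyde 22 (not isolated)
Conditions: OsO4 (2 mol %), NaIO4, 2,6-lutidine, dioxane–H2O, 25 °C; extractive work-up; then NaClO2, NaH2PO4, 2-methyl-2-butene, t-BuOH–H2O, 0 to 25 °C
Reagents that add atoms: sodium periodate, [Na+].[O-]I(=O)(=O)=O (with catalytic osmium tetroxide, O=[Os](=O)(=O)=O, source of the aldehyde oxygen); sodium chlorite, [Na+].[O-]Cl=O (carboxyl oxygen)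
Why: Lemieux–Johnson cleavage of the terminal alkene followed by Pinnick oxidation of the crude enolisable arylacetaldehyde, with lutidine buffer and a chlorine scavenger to spare the electron-rich ring.

Step 15
Reactants: 23 2-[2-(benzyloxy)-3-methoxy-5-(methoxycarbonyl)phenyl]acetic acid; 24 (S)-4-benzyl-2-oxazolidinone
Product: 26 methyl 3-{2-[(4S)-4-benzyl-2-oxooxazolidin-3-yl]-2-oxoethyl}-4-(benzyloxy)-5-methoxybenzoate, via mixed pivalic anhydride 25 (not isolated)
Conditions: PivCl, Et3N, THF, −20 °C; then LiCl, 24, −20 to 25 °C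
Reagents that add atoms: none
Why: N-Acylation of the oxazolidinone through the mixed pivalic anhydride (LiCl/Et3N activation), which attacks at the unhindered arylacetyl carbonyl.

Step 16
Reactants: 26 methyl 3-{2-[(4S)-4-benzyl-2-oxooxazolidin-3-yl]-2-oxoethyl}-4-(benzyloxy)-5-methoxybenzoate; 1 4-(benzyloxy)-3-methoxybenzaldehyde
Product: 29 methyl 3-{(2S,3S)-1-[(4S)-4-benzyl-2-oxooxazolidin-3-yl]-3-[4-(benzyloxy)-3-methoxyphenyl]-3-hydroxy-1-oxopropan-2-yl}-4-(benzyloxy)-5-methoxybenzoate, via Z-boron enolate 27 (not isolated), via boron aldolate 28 (not isolated)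
Conditions: Bu2BOTf, i-Pr2NEt, CH2Cl2, 0 °C; then 1, −78 to 0 °C; pH 7 buffer, MeOH, 30% H2O2, 0 °C
Reagents that add atoms: none
Why: Evans syn-aldol reaction: the Z-boron enolate reacts through a Zimmerman–Traxler chair with the aldehyde on the enolate face away from the benzyl group of the dipole-minimised auxiliary, which should set both new centres as (2S,3S), the syn relationship of the ring C arm.

Step 17
Reactants: 29 methyl 3-{(2S,3S)-1-[(4S)-4-benzyl-2-oxooxazolidin-3-yl]-3-[4-(benzyloxy)-3-methoxyphenyl]-3-hydroxy-1-oxopropan-2-yl}-4-(benzyloxy)-5-methoxybenzoate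
Product: 30 (1S,2R)-1-[4-(benzyloxy)-3-methoxyphenyl]-2-[2-(benzyloxy)-5-(hydroxymethyl)-3-methoxyphenyl]propane-1,3-diol
Conditions: LiBH4, MeOH (2 equiv), THF, 0 °C, then 45 °C
Reagents that add atoms: none
Why: Reductive removal of the auxiliary by LiBH4 at the exocyclic carbonyl at 0 °C, then slower borohydride reduction of the benzoate ester on warming; once the imide carbonyl is gone neither stereocentre can enolise or undergo retro-aldol cleavage.

Step 18
Reactants: 30 (1S,2R)-1-[4-(benzyloxy)-3-methoxyphenyl]-2-[2-(benzyloxy)-5-(hydroxymethyl)-3-methoxyphenyl]propane-1,3-diol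
Product: 31 {4-(benzyloxy)-3-[(4S,5R)-4-(4-benzyloxy-3-methoxyphenyl)-2,2-dimethyl-1,3-dioxan-5-yl]-5-methoxyphenyl}methanol (cis)
Conditions: Me2C(OMe)2, PPTS (cat.), CH2Cl2, 25 °C; brief MeOH quench
Reagents that add atoms: 2,2-dimethoxypropane, COC(C)(C)OC
Why: Acid-catalysed transacetalisation, in which only the 1,3-diol can form the six-membered isopropylidene acetal (aryl on C4 equatorial, aryl on C5 axial), leaving the benzylic CH2OH free.

Step 19
Reactants: 31 {4-(benzyloxy)-3-[(4S,5R)-4-(4-benzyloxy-3-methoxyphenyl)-2,2-dimethyl-1,3-dioxan-5-yl]-5-methoxyphenyl}methanol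
Product: 32 (4S,5R)-4-(4-benzyloxy-3-methoxyphenyl)-5-[2-benzyloxy-5-(bromomethyl)-3-methoxyphenyl]-2,2-dimethyl-1,3-dioxane
Conditions: CBr4, PPh3, CH2Cl2, 0 °C
Reagents that add atoms: carbon tetrabromide, BrC(Br)(Br)Br
Why: Appel reaction under neutral conditions, which the acetonide tolerates; the bromide is used crude.

Step 20
Reactants: 17 (4S)-4-{4-benzyloxy-3-[(4S,5S)-4-(4-benzyloxy-3-methoxyphenyl)-1,3-dioxan-5-yl]-5-methoxybenzyl}dihydrofuran-2(3H)-one; 32 (4S,5R)-4-(4-benzyloxy-3-methoxyphenyl)-5-[2-benzyloxy-5-(bromomethyl)-3-methoxyphenyl]-2,2-dimethyl-1,3-dioxane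
Product: 34 (3S,4S)-3,4-dibenzyl lactone carrying four benzyl ethers, the ring B arm as methylene acetal and the ring C arm as acetonide, via lithium enolate 33 (not isolated)
Conditions: LiN(SiMe3)2, THF, −78 °C; then 32, THF–DMPU, −78 to −30 °C
Reagents that add atoms: none
Why: Alkylation of the lactone lithium enolate with a benzylic bromide, which approaches anti to the C4 substituent and should set C3 as S (trans), as is general for 4-benzylbutyrolactones.

Step 21
Reactants: 34 fully protected (3S,4S)-lactone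
Product: 36 tetra-O-benzyl ether of the target (both 1,3-diols free), via acetonide diol 35 (not isolated)
Conditions: TMSOTf, 2,2'-bipyridyl, CH2Cl2, 0 to 25 °C; then H2O; then AcOH–THF–H2O, 40 °C
Reagents that add atoms: none
Why: Silyl triflate/2,2'-bipyridyl cleavage of the methylene acetal through an N-(alkoxymethyl)bipyridinium salt that water hydrolyses, then mild acid hydrolysis of the isopropylidene acetal; the buffered activation is chosen so that the para-benzyloxybenzylic C–O bonds are not ionised and the carbinol centres are kept.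

Step 22
Reactants: 36 tetra-O-benzyl ether of the target
Product: 37 CNP0113972.1, (3S,4S)-3-{4-hydroxy-3-[(1S,2R)-1,3-dihydroxy-1-(4-hydroxy-3-methoxyphenyl)propan-2-yl]-5-methoxybenzyl}-4-{4-hydroxy-3-[(1S,2S)-1,3-dihydroxy-1-(4-hydroxy-3-methoxyphenyl)propan-2-yl]-5-methoxybenzyl}dihydrofuran-2(3H)-one
Conditions: H2 (1 atm), Pd/C, EtOAc–MeOH, 25 °C
Reagents that add atoms: none
Why: Hydrogenolysis of the four aryl benzyl ethers over palladium on carbon under neutral conditions, which should leave the secondary benzylic alcohols and the lactone intact.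

**Compound list**

1 | 4-(benzyloxy)-3-methoxybenzaldehyde | COc1cc(C=O)ccc1OCc1ccccc1 | starting material
2 | [4-(benzyloxy)-3-methoxyphenyl]methanol | COc1cc(CO)ccc1OCc1ccccc1 | intermediate
3 | 4-(benzyloxy)-3-methoxybenzyl bromide | COc1cc(CBr)ccc1OCc1ccccc1 | intermediate
4 | diethyl [4-(benzyloxy)-3-methoxybenzyl]phosphonate | CCOP(=O)(Cc1ccc(OCc2ccccc2)c(OC)c1)OCC | intermediate
5 | 5-bromo-2-hydroxy-3-methoxybenzaldehyde | COc1cc(Br)cc(C=O)c1O | starting material
6 | 2-[(E)-2-(4-benzyloxy-3-methoxyphenyl)ethenyl]-4-bromo-6-methoxyphenol | COc1cc(/C=C/c2cc(Br)cc(OC)c2O)ccc1OCc1ccccc1 | intermediate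
7 | 2-[(E)-2-(4-benzyloxy-3-methoxyphenyl)ethenyl]-4-bromo-6-methoxyphenyl pivalate | COc1cc(/C=C/c2cc(Br)cc(OC)c2OC(=O)C(C)(C)C)ccc1OCc1ccccc1 | intermediate
8 | formaldehyde (from paraformaldehyde) | C=O | starting material
9 | 2-[(4S,5S)-4-(4-benzyloxy-3-methoxyphenyl)-1,3-dioxan-5-yl]-4-bromo-6-methoxyphenyl pivalate | COc1cc([C@H]2OCOC[C@@H]2c3cc(Br)cc(OC)c3OC(=O)C(C)(C)C)ccc1OCc4ccccc4 | intermediate
10 | 2-[(4S,5S)-4-(4-benzyloxy-3-methoxyphenyl)-1,3-dioxan-5-yl]-4-bromo-6-methoxyphenol | COc1cc([C@H]2OCOC[C@@H]2c3cc(Br)cc(OC)c3O)ccc1OCc4ccccc4 | intermediate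
11 | (4S,5S)-4-(4-benzyloxy-3-methoxyphenyl)-5-(2-benzyloxy-5-bromo-3-methoxyphenyl)-1,3-dioxane | COc1cc([C@H]2OCOC[C@@H]2c3cc(Br)cc(OC)c3OCc4ccccc4)ccc1OCc5ccccc5 | intermediate
12 | dimethyl malonate | COC(=O)CC(=O)OC | starting material
13 | (S)-epichlorohydrin | ClC[C@@H]1CO1 | starting material
14 | methyl (1R,5S)-2-oxo-3-oxabicyclo[3.1.0]hexane-1-carboxylate | O=C1OC[C@H]2C[C@@]12C(=O)OC | intermediate
15 | arylmagnesium bromide derived from 11 | COc1cc([C@H]2OCOC[C@@H]2c3cc([Mg]Br)cc(OC)c3OCc4ccccc4)ccc1OCc5ccccc5 | intermediate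
16 | methyl (3R,4S)-4-{4-benzyloxy-3-[(4S,5S)-4-(4-benzyloxy-3-methoxyphenyl)-1,3-dioxan-5-yl]-5-methoxybenzyl}-2-oxotetrahydrofuran-3-carboxylate | COc1cc([C@H]2OCOC[C@@H]2c3cc(C[C@@H]4COC(=O)[C@H]4C(=O)OC)cc(OC)c3OCc5ccccc5)ccc1OCc6ccccc6 | intermediate
17 | (4S)-4-{4-benzyloxy-3-[(4S,5S)-4-(4-benzyloxy-3-methoxyphenyl)-1,3-dioxan-5-yl]-5-methoxybenzyl}dihydrofuran-2(3H)-one | COc1cc([C@H]2OCOC[C@@H]2c3cc(C[C@@H]4COC(=O)C4)cc(OC)c3OCc5ccccc5)ccc1OCc6ccccc6 | intermediate
18 | methyl 4-hydroxy-3-methoxybenzoate (methyl vanillate) | COC(=O)c1ccc(O)c(OC)c1 | starting material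
19 | methyl 4-(allyloxy)-3-methoxybenzoate | COC(=O)c1ccc(OCC=C)c(OC)c1 | intermediate
20 | methyl 3-allyl-4-hydroxy-5-methoxybenzoate | COC(=O)c1cc(CC=C)c(O)c(OC)c1 | intermediate
21 | methyl 3-allyl-4-(benzyloxy)-5-methoxybenzoate | COC(=O)c1cc(CC=C)c(OCc2ccccc2)c(OC)c1 | intermediate
22 | methyl 4-(benzyloxy)-3-methoxy-5-(2-oxoethyl)benzoate | COC(=O)c1cc(CC=O)c(OCc2ccccc2)c(OC)c1 | intermediate
23 | 2-[2-(benzyloxy)-3-methoxy-5-(methoxycarbonyl)phenyl]acetic acid | COC(=O)c1cc(CC(=O)O)c(OCc2ccccc2)c(OC)c1 | intermediate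
24 | (S)-4-benzyl-2-oxazolidinone | O=C1N[C@@H](Cc2ccccc2)CO1 | starting material
25 | mixed anhydride of 23 with pivalic acid | COC(=O)c1cc(CC(=O)OC(=O)C(C)(C)C)c(OCc2ccccc2)c(OC)c1 | intermediate
26 | methyl 3-{2-[(4S)-4-benzyl-2-oxooxazolidin-3-yl]-2-oxoethyl}-4-(benzyloxy)-5-methoxybenzoate | COC(=O)c1cc(CC(=O)N2[C@@H](Cc3ccccc3)COC2=O)c(OCc4ccccc4)c(OC)c1 | intermediate
27 | Z-dibutylboron enolate of 26 | COC(=O)c1cc(/C=C(\OB(CCCC)CCCC)N2[C@@H](Cc3ccccc3)COC2=O)c(OCc4ccccc4)c(OC)c1 | intermediate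
28 | dibutylboron aldolate of 29 | COC(=O)c1cc([C@H](C(=O)N2[C@@H](Cc3ccccc3)COC2=O)[C@H](OB(CCCC)CCCC)c4ccc(OCc5ccccc5)c(OC)c4)c(OCc6ccccc6)c(OC)c1 | intermediate
29 | methyl 3-{(2S,3S)-1-[(4S)-4-benzyl-2-oxooxazolidin-3-yl]-3-[4-(benzyloxy)-3-methoxyphenyl]-3-hydroxy-1-oxopropan-2-yl}-4-(benzyloxy)-5-methoxybenzoate | COC(=O)c1cc([C@H](C(=O)N2[C@@H](Cc3ccccc3)COC2=O)[C@H](O)c4ccc(OCc5ccccc5)c(OC)c4)c(OCc6ccccc6)c(OC)c1 | intermediate
30 | (1S,2R)-1-[4-(benzyloxy)-3-methoxyphenyl]-2-[2-(benzyloxy)-5-(hydroxymethyl)-3-methoxyphenyl]propane-1,3-diol | OCc1cc([C@H](CO)[C@H](O)c2ccc(OCc3ccccc3)c(OC)c2)c(OCc4ccccc4)c(OC)c1 | intermediate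
31 | {4-(benzyloxy)-3-[(4S,5R)-4-(4-benzyloxy-3-methoxyphenyl)-2,2-dimethyl-1,3-dioxan-5-yl]-5-methoxyphenyl}methanol | OCc1cc([C@@H]2COC(C)(C)O[C@@H]2c3ccc(OCc4ccccc4)c(OC)c3)c(OCc5ccccc5)c(OC)c1 | intermediate
32 | (4S,5R)-4-(4-benzyloxy-3-methoxyphenyl)-5-[2-benzyloxy-5-(bromomethyl)-3-methoxyphenyl]-2,2-dimethyl-1,3-dioxane | BrCc1cc([C@@H]2COC(C)(C)O[C@@H]2c3ccc(OCc4ccccc4)c(OC)c3)c(OCc5ccccc5)c(OC)c1 | intermediate
33 | lithium enolate of 17 | COc1cc([C@H]2OCOC[C@@H]2c3cc(C[C@@H]4COC(O[Li])=C4)cc(OC)c3OCc5ccccc5)ccc1OCc6ccccc6 | intermediate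
34 | (3S,4S)-lactone with four benzyl ethers, ring B arm as (4S,5S)-1,3-dioxane, ring C arm as (4S,5R)-acetonide | COc1cc([C@H]2OCOC[C@@H]2c3cc(C[C@@H]4COC(=O)[C@H]4Cc5cc(OC)c(OCc6ccccc6)c([C@@H]7COC(C)(C)O[C@@H]7c8ccc(OCc9ccccc9)c(OC)c8)c5)cc(OC)c3OCc%10ccccc%10)ccc1OCc%11ccccc%11 | intermediate
35 | (3S,4S)-lactone with four benzyl ethers, ring B arm as free (1S,2S)-diol, ring C arm as acetonide | COc1cc([C@@H](O)[C@H](CO)c2cc(C[C@@H]3COC(=O)[C@H]3Cc4cc(OC)c(OCc5ccccc5)c([C@@H]6COC(C)(C)O[C@@H]6c7ccc(OCc8ccccc8)c(OC)c7)c4)cc(OC)c2OCc9ccccc9)ccc1OCc%10ccccc%10 | intermediate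
36 | tetra-O-benzyl ether of the target | COc1cc([C@@H](O)[C@H](CO)c2cc(C[C@@H]3COC(=O)[C@H]3Cc4cc(OC)c(OCc5ccccc5)c([C@H](CO)[C@H](O)c6ccc(OCc7ccccc7)c(OC)c6)c4)cc(OC)c2OCc8ccccc8)ccc1OCc9ccccc9 | intermediate
37 | CNP0113972.1 | COc1cc([C@@H](O)[C@H](CO)c2cc(C[C@@H]3COC(=O)[C@H]3Cc3cc(OC)c(O)c([C@H](CO)[C@H](O)c4ccc(O)c(OC)c4)c3)cc(OC)c2O)ccc1O | target

**Totals**

Total step count: 22.
Longest linear sequence: 12 steps (steps 1–7, 9, 10, 20, 21, 22; the branch through steps 11–19 and 20–22 is equally long).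

**Steps most likely to fail**

Step 6. The stilbene may turn over slowly in the confined acid, the electrophile may add in part at the ring A side, and discrimination between the alkene faces may be poor. The fallback builds the same dioxane by auxiliary-controlled aldol chemistry; it sets out from 5 and returns at 11. Benzylation of 5 (BnBr, K2CO3, DMF) should give 2-(benzyloxy)-5-bromo-3-methoxybenzaldehyde F1. Reductive cyanation with TosMIC (KOtBu, DME, −40 °C; then MeOH, reflux) should give 2-[2-(benzyloxy)-5-bromo-3-methoxyphenyl]acetonitrile F2, and hydrolysis (KOH, EtOH–H2O, reflux) the arylacetic acid F3. Acylation of (R)-4-benzyl-2-oxazolidinone (PivCl, Et3N, LiCl) should give the imide F4. An Evans syn-aldol reaction with 1 (Bu2BOTf, i-Pr2NEt) should give the (2R,3R) adduct F5, in which the aryl-bearing carbon already has the configuration needed and the carbinol carbon the opposite one. LiBH4 should give the (1R,2S)-diol F6. Dimethoxymethane with catalytic TfOH in CH2Cl2 should first close the cis-dioxane F7 and then, on longer exposure, equilibrate the para-benzyloxybenzylic centre C4 through the reversibly formed benzylic cation to the ring with both aryl groups equatorial, which is 11.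

Step 21. Heterolysis of the para-benzyloxybenzylic C–O bonds may compete with attack at the acetal carbon, leading to elimination or epimerisation at the carbinol carbons. The fallback first makes the outer rings electron-poor and then opens the acetals; it sets out from 34 and returns at 37. Hydrogenolysis of 34 (H2, Pd/C, EtOAc–MeOH) should give the tetraphenol with both acetals intact F8. Acetylation (Ac2O, pyridine) should give the tetra-aryl acetate F9, whose para-acetoxy rings no longer stabilise a benzylic cation. TMSOTf/2,2'-bipyridyl followed by aqueous acetic acid should then open both acetals to the tetra-aryl acetate of the target F10. Brief methanolysis (K2CO3, MeOH, 0 °C, then mildly acidic work-up to keep the lactone closed) should give 37.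

Step 9. Magnesium insertion into the large aryl bromide may stall, or the aryl nucleophile may attack the ester or lactone carbonyl instead of the cyclopropane CH2. The fallback builds the 4-benzyl lactone by the Stobbe and asymmetric hydrogenation sequence; it sets out from 11 and returns at 17. Bromine–lithium exchange and formylation (n-BuLi, THF, −78 °C; DMF) should give the aldehyde F11. Stobbe condensation with dimethyl succinate (NaOMe, MeOH, reflux) should give the (E)-arylidene succinic half-ester F12. Hydrogenation with Rh(cod)2BF4 and the antipode of a chiral bisphosphine such as Me-DuPhos that delivers the (S) acid (H2, MeOH) should give the (S)-2-(arylmethyl)succinic acid 1-methyl ester F13. Reduction of the ester in the potassium carboxylate with Ca(BH4)2 (from CaCl2 and NaBH4, EtOH), then acid lactonisation, should give 17.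

**Further compounds**

F1 | step 6 | 2-(benzyloxy)-5-bromo-3-methoxybenzaldehyde | COc1cc(Br)cc(C=O)c1OCc1ccccc1
F2 | step 6 | 2-[2-(benzyloxy)-5-bromo-3-methoxyphenyl]acetonitrile | COc1cc(Br)cc(CC#N)c1OCc1ccccc1
F3 | step 6 | 2-[2-(benzyloxy)-5-bromo-3-methoxyphenyl]acetic acid | COc1cc(Br)cc(CC(=O)O)c1OCc1ccccc1
F4 | step 6 | (R)-4-benzyl-3-{2-[2-(benzyloxy)-5-bromo-3-methoxyphenyl]acetyl}oxazolidin-2-one | COc1cc(Br)cc(CC(=O)N2[C@H](Cc3ccccc3)COC2=O)c1OCc1ccccc1
F5 | step 6 | (R)-4-benzyl-3-{(2R,3R)-2-[2-(benzyloxy)-5-bromo-3-methoxyphenyl]-3-[4-(benzyloxy)-3-methoxyphenyl]-3-hydroxypropanoyl}oxazolidin-2-one | COc1cc(Br)cc([C@@H](C(=O)N2[C@H](Cc3ccccc3)COC2=O)[C@@H](O)c2ccc(OCc3ccccc3)c(OC)c2)c1OCc1ccccc1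
F6 | step 6 | (1R,2S)-1-[4-(benzyloxy)-3-methoxyphenyl]-2-[2-(benzyloxy)-5-bromo-3-methoxyphenyl]propane-1,3-diol | COc1cc(Br)cc([C@@H](CO)[C@@H](O)c2ccc(OCc3ccccc3)c(OC)c2)c1OCc1ccccc1
F7 | step 6 | (4R,5S)-4-(4-benzyloxy-3-methoxyphenyl)-5-(2-benzyloxy-5-bromo-3-methoxyphenyl)-1,3-dioxane (cis) | COc1cc([C@@H]2OCOC[C@@H]2c3cc(Br)cc(OC)c3OCc4ccccc4)ccc1OCc5ccccc5
F8 | step 21 | tetraphenol of 34 with methylene acetal and acetonide intact | COc1cc([C@H]2OCOC[C@@H]2c3cc(C[C@@H]4COC(=O)[C@H]4Cc5cc(OC)c(O)c([C@@H]6COC(C)(C)O[C@@H]6c7ccc(O)c(OC)c7)c5)cc(OC)c3O)ccc1O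
F9 | step 21 | tetra-aryl acetate of F8 | COc1cc([C@H]2OCOC[C@@H]2c3cc(C[C@@H]4COC(=O)[C@H]4Cc5cc(OC)c(OC(C)=O)c([C@@H]6COC(C)(C)O[C@@H]6c7ccc(OC(C)=O)c(OC)c7)c5)cc(OC)c3OC(C)=O)ccc1OC(C)=O
F10 | step 21 | tetra-aryl acetate of the target | COc1cc([C@@H](O)[C@H](CO)c2cc(C[C@@H]3COC(=O)[C@H]3Cc4cc(OC)c(OC(C)=O)c([C@H](CO)[C@H](O)c5ccc(OC(C)=O)c(OC)c5)c4)cc(OC)c2OC(C)=O)ccc1OC(C)=O
F11 | step 9 | 4-(benzyloxy)-3-[(4S,5S)-4-(4-benzyloxy-3-methoxyphenyl)-1,3-dioxan-5-yl]-5-methoxybenzaldehyde | COc1cc([C@H]2OCOC[C@@H]2c3cc(C=O)cc(OC)c3OCc4ccccc4)ccc1OCc5ccccc5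
F12 | step 9 | (E)-4-aryl-3-(methoxycarbonyl)but-3-enoic acid from F11 | COc1cc([C@H]2OCOC[C@@H]2c3cc(/C=C(\CC(=O)O)C(=O)OC)cc(OC)c3OCc4ccccc4)ccc1OCc5ccccc5
F13 | step 9 | (S)-2-(arylmethyl)succinic acid 1-methyl ester from F12 | COc1cc([C@H]2OCOC[C@@H]2c3cc(C[C@@H](CC(=O)O)C(=O)OC)cc(OC)c3OCc4ccccc4)ccc1OCc5ccccc5
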